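**Remarks on the chemistry (compound numbers are those of the steps and the compound list)**

- Structure check: 14 and 16 were compared atom by atom with the target 15. In 16 the quinone carbonyls sit on C2' and C5', the methoxyl on C4' and the chromone on C1'; 14 lacks only the C5' oxygen. Ring A, the C3 prenyl group and both methoxyls are the same in all three, so no connectivity needs correcting.
- Design change, ring A electrophile: an aroyl chloride with an ortho methoxymethyl ether is a poor partner. Such chlorides tend to close onto the acetal oxygen with loss of chloromethane, and a di-ortho-substituted aroyl chloride is expected to acylate a trisubstituted enolate largely on oxygen. Ring A therefore enters as aldehyde 9, and the C3–C4 bond is made by aldol addition and oxidation.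
- Design change, source of ring A: directed lithiation of the methoxymethyl ether of 3-fluoro-5-methoxyphenol has three candidate sites, each flanked by two directing groups, and offers no firm control. Ring A is instead taken from 6, which already holds fluorine, the formyl carbon and both oxygens; its two methyl ethers are told apart by chelation.
- Assumption: 6 is taken to be a catalogue compound; if not at hand, Vilsmeier–Haack formylation of 1-fluoro-3,5-dimethoxybenzene is its usual one-step source.

## Structural features

Artoindonesianin Q is a 3-prenylflavone: benzo ring A (C5 hydroxyl, C7 methoxyl) is fused to the γ-pyrone ring C, whose C2 carries aryl ring B and whose C3 carries a 3-methylbut-2-enyl chain. Ring B is a 2',5'-dihydroxy-4'-methoxyphenyl group, a methoxyhydroquinone joined to C2 through C1'. The molecule has no stereocentre, so no stereocentres stand next to each other and no stereocontrol is needed; the trisubstituted prenyl alkene is brought in intact. The fragile parts are the electron-rich hydroquinone (air and oxidants convert it to the quinone), the prenyl alkene (strong protic or Lewis acids, electrophilic oxidants) and, on the way, a 2-prenyl-1,3-diketone prone to retro-Claisen cleavage. The real difficulty is twofold. First, the fully substituted C2=C3 bond must be built with an ortho-oxygenated aryl group on one carbon and the prenyl group on the other. Second, exactly three of five oxygens (C5, C2', C5') must end free and two (C7, C4') methylated, without a demethylation that the prenyl group would not survive. The key step exploits the fact that C5' is para to the C2' hydroxyl, ortho to the C4' methoxyl and the only open position so placed, so the C5' oxygen can be added last, by oxidation of a simpler 2'-hydroxy-4'-methoxyphenyl ring.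

## Logic of the disconnections

**15 ⇒ 16.** No skeletal bond is cut; only the O–H bonds at C2' and C5' are removed, turning ring B into a para-quinone. Any oxidation able to place oxygen on C5' will not stop at 15, because 15 is oxidised more readily than the phenol it comes from; 16 is therefore the true product of that oxidation and an air-stable resting point. The gain is that the air-sensitive ring B appears only in the last operation. The forward step must be a two-electron reduction that leaves the γ-pyrone carbonyl, the C2=C3 bond and the prenyl alkene alone.

**16 ⇒ 14.** The C5'–O bond is cut. C5' is para to the C2' oxygen and ortho to the C4' methoxyl, which is where a phenol oxidation places oxygen unaided. Removing it leaves a ring B with two oxygens, available in one piece from 1. The gain is one oxygen, one protecting group and all hydroquinone handling removed from steps 1 to 8. The demand is heavy: the oxidation must act on ring B and not on ring A or the alkene, must choose C5' over C3', and must run on free phenols, since a ring A acetal could not be removed afterwards without exposing a quinone or hydroquinone to acid.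

**14 ⇒ 13.** The O–H bonds at C5 and C2' are exchanged for acetal O–C bonds. Both phenols must be masked for the enolate chemistry. The C2' oxygen in particular must stay masked until ring C exists, or it would condense with the ring A carbonyl of 12 and give the isomeric chromone with the rings in exchanged roles. Acetals are preferred to methyl or benzyl ethers because their removal needs neither a boron halide nor hydrogenation, both of which endanger the prenyl group. The forward step needs acid mild enough for a trisubstituted alkene.

**13 ⇒ 12.** The O1–C8a bond is cut, opening ring C to a 2-prenyl-1,3-diketone with fluorine on the future C8a. All carbon–carbon bonds of the flavone then lie in an acyclic precursor, and the direction of ring closure is decided by which ring carries fluorine. The forward step is an enolate SNAr on a ring activated only by the ortho carbonyl. The two ring A oxygens are meta to fluorine, which keeps this feasible, but the diketone must be kept from hydroxide.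

**12 ⇒ 11 ⇒ 5 + 9.** The C3–C4 bond is cut at the alcohol oxidation level (11), one oxidation state below 12. Addition of a crowded enolate to a non-enolisable aldehyde can only form the C–C bond, whereas acylation of the same enolate would compete with O-acylation; the price is one oxidation step. The cut divides the molecule into a ring B ketone and a ring A aldehyde of similar size. The forward aldol needs the pre-formed enolate 10 and a cold quench; its stereochemistry is irrelevant.

**5 ⇒ 2 + 3.** The C3–C1'' bond is cut, separating the prenyl group as electrophile 3 from methyl ketone 2 through enolate 4. The prenyl group thus enters before the crowded C2=C3 bond exists, by a simple alkylation. The demand is mono-alkylation of a methyl ketone.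

**2 ⇒ 1 and 9 ⇒ 8 ⇒ 6.** Only O–C bonds to protecting groups are cut. 1 already contains ring B with its two oxygens differentiated. In 6 the formyl group directs cleavage to its ortho methyl ether through chelate 7, so the future C5 oxygen can be re-protected as an acetal in 9 while the C7 methyl ether stays. The forward demand is a chelation-controlled mono-demethylation, done before any alkene is present.

## Other disconnections considered

**Alternative 1:** The cut runs through C3–C4 and O1–C2 and divides ring C into salicylaldehyde A1 and internal aryl prenyl alkyne A2. In the forward step [Cp*RhCl2]2 (trivalent rhodium) with Cu(OAc)2 (divalent copper) as oxidant activates the formyl C–H bond of A1 under direction of the phenol. A2 then inserts into the acyl–rhodium bond, and C–O reductive elimination closes ring C to give A3.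
- In its favour: two bonds and ring C form in one operation from two fragments, and by analogy with related annulations the aryl-bearing alkyne carbon should end next to oxygen, as required.
- Against it: A2 is a 1,4-enyne whose doubly activated CH2 invites isomerisation to an allene or diene under the metal conditions. Its ortho acetal crowds the insertion, and the C6 methoxyl of A1 crowds the formyl group and favours decarbonylation. After A3, the C5 methyl ether must be cleaved by a boron halide in the presence of the prenyl group, with the hydroquinone liberated in the same acidic step.
- Comparison: on convergence and step count this alternative is the better one, probably by two or three steps. On structure it is also better in one respect: both ring B oxygens are present from the start, so no regiochemical question arises at a late oxidation. Mechanistically it is the weaker plan, since it rests on an insertion of uncertain compatibility with the skipped enyne and ends in a Lewis-acid demethylation. The chosen route uses only enolate chemistry, SNAr and dilute acid before its single demanding step.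

**Alternative 2:** The cut is the C2=C3 bond. In the forward step, heating the acyl phosphorane ester A4 lets the prenyl-bearing ylide carbon add to the neighbouring aryl ester carbonyl. The four-membered intermediate collapses with extrusion of the phosphorus as its oxide and closes ring C to give A5.
- In its favour: the regiochemistry of ring C is unambiguous, the key step is thermal and neutral, and all oxygens are in place, so acetal removal gives 15 directly with no redox step. In that respect it is the equal or better of the chosen plan.
- Against it: a fully substituted, acyl-stabilised ylide carbon must attack the ester of an electron-rich, ortho-substituted benzoic acid, the least reactive pairing for an ester Wittig reaction. A4 is also awkward to reach. Halogenation next to the ketone is not compatible with the prenyl alkene, so the ylide would have to be prenylated at carbon and re-formed. The aryl ester can also migrate under base by the Baker–Venkataraman pathway.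
- Comparison: three acetals instead of two, a separately built fully oxygenated ring B acid, and no saving in steps. The chosen plan trades the certainty of pre-installed oxygens for simpler building blocks and a late oxidation.

**Alternative 3:** The cut is O1–C8a, the same bond as in step 7 of the chosen route, but on diketone A6 with all five oxygens as methyl ethers; enolate SNAr gives A7.
- In its favour: the ring closure is mechanistically identical, so the two plans are equal there. The building blocks are plain methyl ethers, no acetal is handled, ring B oxygenation is fixed from the start, and A7 should be reached in fewer steps, so it is better on step count and protecting-group economy up to that point.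
- Against it: three of five methyl ethers (C5, C2', C5') must then go while C7 and C4' stay. The C5 ether could be cleaved by chelation with BCl3, and the para-related C2'/C5' pair removed oxidatively with (NH4)2Ce(NO3)6 (tetravalent cerium) to reach the same quinone 16, followed by the same reduction. Both reagents meet the prenyl alkene, however, and the cerium oxidant must choose the para pair over the ortho C4'/C5' pair.
- Comparison: equal on ring closure and final reduction, and shorter overall. The chosen plan is safer in the endgame, because it installs one oxygen at a tunable electrode potential and removes only acid-labile acetals.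

Key step: step 9

## Route

Step 1
Reactants: 1 paeonol, 1-(2-hydroxy-4-methoxyphenyl)ethanone
Product: 2 1-[4-methoxy-2-(methoxymethoxy)phenyl]ethanone
Conditions: MOMCl, K2CO3, acetone, reflux
Reagents that add atoms: chloromethyl methyl ether (MOMCl), COCCl
Why: Williamson-type O-alkylation (MOM ether formation); the chelated phenol calls for carbonate in refluxing acetone, not an amine base. The acetal masks the C2' oxygen through all enolate steps and keeps it from closing a pyranone onto the wrong carbonyl later.

Step 2
Reactants: 2 1-[4-methoxy-2-(methoxymethoxy)phenyl]ethanone; 3 prenyl bromide, 1-bromo-3-methylbut-2-ene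
Product: 5 1-[4-methoxy-2-(methoxymethoxy)phenyl]-5-methylhex-4-en-1-one, via lithium enolate 4 (not isolated)
Conditions: LiN(i-Pr)2, THF, −78 °C; then 3, −78 → 0 °C
Reagents that add atoms: none
Why: Kinetic deprotonation of the methyl ketone gives enolate 4, which is C-alkylated by the allylic bromide in an SN2 reaction (ketone enolate alkylation); one equivalent of base and low temperature limit a second alkylation. The trisubstituted alkene is carried over unchanged.

Step 3
Reactants: 6 2-fluoro-4,6-dimethoxybenzaldehyde
Product: 8 2-fluoro-6-hydroxy-4-methoxybenzaldehyde, via aryloxydichloroborane 7 (not isolated)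
Conditions: BCl3, CH2Cl2, −78 → 0 °C; then H2O
Reagents that add atoms: none
Why: Chelation-controlled ether cleavage: BCl3 binds the formyl oxygen and the neighbouring C6 methoxy oxygen in a six-membered chelate, and chloride removes only that methyl group to give 7, which work-up hydrolyses. The C4 methoxyl cannot chelate, and it and the C–F bond are left alone.

Step 4
Reactants: 8 2-fluoro-6-hydroxy-4-methoxybenzaldehyde
Product: 9 2-fluoro-4-methoxy-6-(methoxymethoxy)benzaldehyde
Conditions: MOMCl, i-Pr2NEt, CH2Cl2, 0 °C → rt
Reagents that add atoms: chloromethyl methyl ether (MOMCl), COCCl
Why: MOM ether formation on an acidic salicylaldehyde-type phenol with an amine base. The acetal withstands the enolate, oxidant and carbonate of steps 5 to 7 and later leaves together with the ring B acetal.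

Step 5
Reactants: 5 1-[4-methoxy-2-(methoxymethoxy)phenyl]-5-methylhex-4-en-1-one; 9 2-fluoro-4-methoxy-6-(methoxymethoxy)benzaldehyde
Product: 11 2-{[2-fluoro-4-methoxy-6-(methoxymethoxy)phenyl](hydroxy)methyl}-1-[4-methoxy-2-(methoxymethoxy)phenyl]-5-methylhex-4-en-1-one (syn/anti mixture), via lithium enolate 10 (not isolated)
Conditions: LiN(i-Pr)2, THF, −78 °C; then 9, −78 °C; AcOH, −78 °C
Reagents that add atoms: none
Why: Directed (crossed) aldol addition of pre-formed enolate 10 to the non-enolisable aldehyde 9; the cold acidic quench forestalls retro-aldol reaction. Two stereocentres arise without control, which is immaterial because step 6 removes one and step 7 the other.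

Step 6
Reactants: 11 aldol adduct (syn/anti mixture)
Product: 12 1-[2-fluoro-4-methoxy-6-(methoxymethoxy)phenyl]-3-[4-methoxy-2-(methoxymethoxy)phenyl]-2-(3-methylbut-2-enyl)propane-1,3-dione (racemic)
Conditions: Dess–Martin periodinane, CH2Cl2, rt
Reagents that add atoms: none
Why: Dess–Martin oxidation of a β-hydroxy ketone to the 1,3-diketone, a mild hypervalent-iodine oxidation that tolerates aryl acetals and the trisubstituted alkene and does not cleave the β-dicarbonyl.

Step 7
Reactants: 12 2-prenyl-1,3-diketone
Product: 13 7-methoxy-5-(methoxymethoxy)-2-[4-methoxy-2-(methoxymethoxy)phenyl]-3-(3-methylbut-2-enyl)chromen-4-one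
Conditions: K2CO3, dry DMF, 70 °C
Reagents that add atoms: none
Why: Intramolecular SNAr (addition–elimination): carbonate removes the C2 proton of the diketone, and the enolate oxygen on the ring B side attacks the fluorine-bearing carbon ortho to the ring A carbonyl, expelling fluoride and closing the pyranone. The methoxy and acetal groups are meta to fluorine and so do not deactivate that carbon by resonance; ring B offers no leaving group, so only this closure is possible.

Step 8
Reactants: 13 bis(methoxymethyl)-protected flavone
Product: 14 5-hydroxy-2-(2-hydroxy-4-methoxyphenyl)-7-methoxy-3-(3-methylbut-2-enyl)chromen-4-one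
Conditions: HCl (3 M aq., cat.), MeOH, 45 °C
Reagents that add atoms: none
Why: Acid-catalysed acetal exchange (MOM cleavage by methanolysis) frees both phenols, the chelated C5 acetal first. Dilute acid at moderate temperature should spare the prenyl alkene, which has no neighbouring phenol to trap it in a six-membered ring (the C2' hydroxyl could only form an eight-membered ether).

Step 9
Reactants: 14 5-hydroxy-2-(2-hydroxy-4-methoxyphenyl)-7-methoxy-3-(3-methylbut-2-enyl)chromen-4-one
Product: 16 2-[5-hydroxy-7-methoxy-3-(3-methylbut-2-enyl)-4-oxochromen-2-yl]-5-methoxy-1,4-benzoquinone, via hydroquinone 15 (not isolated)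
Conditions: graphite anode, Pt-wire cathode, undivided cell, LiClO4 (0.1 M), MeCN–H2O (4:1), anode potential held just past the first wave of 14, rt
Reagents that add atoms: water, O
Why: At the anode the ring B phenol of 14 gives up two electrons and a proton (through the phenoxyl radical) to form a phenoxonium ion, water adds at C5', and re-aromatisation gives hydroquinone 15, which is oxidised at a less positive potential than 14 and so loses two more electrons and two protons to give 16; the four protons are discharged as hydrogen at the cathode, which keeps the undivided cell near neutral and spares the prenyl group. The closest known reaction type is the anodic oxidation of para-unsubstituted phenols to para-benzoquinones in aqueous acetonitrile, the electrochemical counterpart of the Teuber oxidation. No ring is closed and no stereocentre is formed; one C–O bond (C5'–O) is made. The step needs site selectivity between the two phenols and the alkene: ring B is a free resorcinol monoether and should be the most easily oxidised part, the ring A hydroxyl is hydrogen-bonded to and conjugated with the C4 carbonyl, and the trisubstituted alkene is oxidised only at a clearly more positive potential, so holding the anode just past the first wave of 14 confines the chemistry to ring B. It also needs para over ortho attack by water: C5' is para to the phenoxonium oxygen, ortho to the C4' methoxy donor and unsubstituted, whereas C3' is squeezed between two oxygens and C1' carries the chromone. Because 15 cannot be intercepted, 16 is the planned product; any 16 reduced back to 15 at the small cathode is re-oxidised or simply carried into step 10, and the high water content and low substrate concentration should favour capture by water over phenoxyl coupling.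

Step 10
Reactants: 16 2-[5-hydroxy-7-methoxy-3-(3-methylbut-2-enyl)-4-oxochromen-2-yl]-5-methoxy-1,4-benzoquinone
Product: 15 artoindonesianin Q, 2-(2,5-dihydroxy-4-methoxyphenyl)-5-hydroxy-7-methoxy-3-(3-methylbut-2-enyl)chromen-4-one
Conditions: Na2S2O4, EtOAc–H2O, rt, under N2
Reagents that add atoms: none
Why: Two-electron, two-proton reduction of the para-quinone to the hydroquinone by dithionite in a two-phase system at near-neutral pH. The γ-pyrone carbonyl and the isolated alkene are not reduced by this reagent, and work-up under nitrogen limits re-oxidation.

## Compound list

1 | paeonol, 1-(2-hydroxy-4-methoxyphenyl)ethanone | CC(=O)c1ccc(OC)cc1O | starting material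
2 | 1-[4-methoxy-2-(methoxymethoxy)phenyl]ethanone | CC(=O)c1ccc(OC)cc1OCOC | intermediate
3 | prenyl bromide, 1-bromo-3-methylbut-2-ene | CC(C)=CCBr | starting material
4 | lithium 1-[4-methoxy-2-(methoxymethoxy)phenyl]ethenolate (lithium enolate of 2) | [Li]OC(=C)c1ccc(OC)cc1OCOC | intermediate (not isolated)
5 | 1-[4-methoxy-2-(methoxymethoxy)phenyl]-5-methylhex-4-en-1-one | CC(C)=CCCC(=O)c1ccc(OC)cc1OCOC | intermediate
6 | 2-fluoro-4,6-dimethoxybenzaldehyde | COc1cc(F)c(C=O)c(OC)c1 | starting material
7 | dichloro(3-fluoro-2-formyl-5-methoxyphenoxy)borane | COc1cc(F)c(C=O)c(OB(Cl)Cl)c1 | intermediate (not isolated)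
8 | 2-fluoro-6-hydroxy-4-methoxybenzaldehyde | COc1cc(O)c(C=O)c(F)c1 | intermediate
9 | 2-fluoro-4-methoxy-6-(methoxymethoxy)benzaldehyde | COCOc1cc(OC)cc(F)c1C=O | intermediate
10 | lithium (Z)-1-[4-methoxy-2-(methoxymethoxy)phenyl]-5-methylhexa-1,4-dien-1-olate (lithium enolate of 5; geometry of no consequence) | [Li]O/C(c1ccc(OC)cc1OCOC)=C\CC=C(C)C | intermediate (not isolated)
11 | 2-{[2-fluoro-4-methoxy-6-(methoxymethoxy)phenyl](hydroxy)methyl}-1-[4-methoxy-2-(methoxymethoxy)phenyl]-5-methylhex-4-en-1-one (syn and anti diastereomers, each racemic) | COCOc1cc(OC)cc(F)c1C(O)C(CC=C(C)C)C(=O)c1ccc(OC)cc1OCOC | intermediate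
12 | 1-[2-fluoro-4-methoxy-6-(methoxymethoxy)phenyl]-3-[4-methoxy-2-(methoxymethoxy)phenyl]-2-(3-methylbut-2-enyl)propane-1,3-dione (racemic) | COCOc1cc(OC)cc(F)c1C(=O)C(CC=C(C)C)C(=O)c1ccc(OC)cc1OCOC | intermediate
13 | 7-methoxy-5-(methoxymethoxy)-2-[4-methoxy-2-(methoxymethoxy)phenyl]-3-(3-methylbut-2-enyl)chromen-4-one | COCOc1cc(OC)cc2oc(-c3ccc(OC)cc3OCOC)c(CC=C(C)C)c(=O)c12 | intermediate
14 | 5-hydroxy-2-(2-hydroxy-4-methoxyphenyl)-7-methoxy-3-(3-methylbut-2-enyl)chromen-4-one | COc1ccc(-c2oc3cc(OC)cc(O)c3c(=O)c2CC=C(C)C)c(O)c1 | intermediate
15 | artoindonesianin Q, 2-(2,5-dihydroxy-4-methoxyphenyl)-5-hydroxy-7-methoxy-3-(3-methylbut-2-enyl)chromen-4-one (no stereocentre) | COc1cc(O)c2c(=O)c(CC=C(C)C)c(-c3cc(O)c(OC)cc3O)oc2c1 | target (also passed through, not isolated, in step 9)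
16 | 2-[5-hydroxy-7-methoxy-3-(3-methylbut-2-enyl)-4-oxochromen-2-yl]-5-methoxy-1,4-benzoquinone | COc1cc(O)c2c(=O)c(CC=C(C)C)c(C3=CC(=O)C(OC)=CC3=O)oc2c1 | intermediate

## Step count and weak points

Total step count: 10. Longest linear sequence: 8 steps (steps 1, 2, 5, 6, 7, 8, 9, 10; the ring A branch through steps 3 and 4 is equally long).

**Step 9 (key step).** The most likely failure is loss of selectivity at the electrode: coupling of phenoxyl radicals with build-up of a passivating film on the anode, attack at C3' leading toward an ortho-quinone, or oxidative closure of the C2' oxygen onto the prenyl alkene if the potential drifts upward. All of these follow from ring B and the alkene lying only a few hundred millivolts apart. The fallback sets out from 14 and comes back at 16. It is a Teuber oxidation with two equivalents of (KSO3)2NO (potassium nitrosodisulfonate) in acetone–aqueous KH2PO4 buffer at room temperature. This stoichiometric nitroxyl oxidant delivers the para oxygen itself, is known to turn para-unsubstituted phenols into para-quinones, and leaves isolated alkenes and chelated phenols alone. The fallback makes no compound outside the list (F0).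

**Step 2.** Over-alkylation is the main danger: proton exchange between product 5 and unreacted enolate 4 generates a second enolate that takes up another prenyl group, since both ketones are of similar acidity. The fallback sets out from 2 and comes back at 5 through an activated, mono-alkylating β-keto ester.
- Claisen condensation of 2 with dimethyl carbonate (NaH, THF, reflux) should give methyl 3-[4-methoxy-2-(methoxymethoxy)phenyl]-3-oxopropanoate F1.
- Alkylation of F1 with 3 (K2CO3, acetone) should stop at methyl 2-[4-methoxy-2-(methoxymethoxy)benzoyl]-5-methylhex-4-enoate F2.
- Krapcho dealkoxycarbonylation of F2 (LiCl, wet DMSO, about 140 °C) then gives 5.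

**Step 5.** Incomplete addition or reversal (retro-aldol) is the risk, because a trisubstituted enolate meets a di-ortho-substituted aldehyde and the adduct is crowded. The fallback sets out from 9 and comes back at 12, forming the C3–C4 bond at the ketone oxidation level, where no reversal is possible, and bypassing 11 and step 6.
- Pinnick oxidation of 9 (NaClO2, NaH2PO4, 2-methylbut-2-ene, t-BuOH–H2O) gives 2-fluoro-4-methoxy-6-(methoxymethoxy)benzoic acid F3.
- Carbodiimide coupling of F3 with 1H-benzotriazole gives 1H-benzotriazol-1-yl[2-fluoro-4-methoxy-6-(methoxymethoxy)phenyl]methanone F4, a neutral acyl donor of the kind known to acylate ketone enolates on carbon.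
- Two equivalents of enolate 10 (THF, −78 → 0 °C) with F4 should give 12.

**Step 8.** The risk is acid-promoted addition of chloride, methanol or water across the prenyl alkene while the slower ring B acetal is still being removed. The fallback sets out from 13 and comes back at 14 without protic acid. Me3SiOSO2CF3 with 2,2'-bipyridyl in CH2Cl2 at 0 °C exchanges both aryl acetals for silyl ethers, giving 7-methoxy-2-[4-methoxy-2-(trimethylsilyloxy)phenyl]-3-(3-methylbut-2-enyl)-5-(trimethylsilyloxy)chromen-4-one F5. Neutral water then hydrolyses F5 to 14.

## Further compounds

F0 | step 9 | none | none
F1 | step 2 | methyl 3-[4-methoxy-2-(methoxymethoxy)phenyl]-3-oxopropanoate | COC(=O)CC(=O)c1ccc(OC)cc1OCOC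
F2 | step 2 | methyl 2-[4-methoxy-2-(methoxymethoxy)benzoyl]-5-methylhex-4-enoate (racemic) | COC(=O)C(CC=C(C)C)C(=O)c1ccc(OC)cc1OCOC
F3 | step 5 | 2-fluoro-4-methoxy-6-(methoxymethoxy)benzoic acid | COCOc1cc(OC)cc(F)c1C(=O)O
F4 | step 5 | 1H-benzotriazol-1-yl[2-fluoro-4-methoxy-6-(methoxymethoxy)phenyl]methanone | COCOc1cc(OC)cc(F)c1C(=O)n1nnc2ccccc21
F5 | step 8 | 7-methoxy-2-[4-methoxy-2-(trimethylsilyloxy)phenyl]-3-(3-methylbut-2-enyl)-5-(trimethylsilyloxy)chromen-4-one | COc1ccc(-c2oc3cc(OC)cc(O[Si](C)(C)C)c3c(=O)c2CC=C(C)C)c(O[Si](C)(C)C)c1
A1 | alternative 1 | 2-hydroxy-4,6-dimethoxybenzaldehyde | COc1cc(O)c(C=O)c(OC)c1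
A2 | alternative 1 | 1-methoxy-2,5-bis(methoxymethoxy)-4-(5-methylhex-4-en-1-ynyl)benzene | COCOc1cc(OC)c(OCOC)cc1C#CCC=C(C)C
A3 | alternative 1 | 2-[2,5-bis(methoxymethoxy)-4-methoxyphenyl]-5,7-dimethoxy-3-(3-methylbut-2-enyl)chromen-4-one | COc1cc(OC)c2c(=O)c(CC=C(C)C)c(-c3cc(OCOC)c(OC)cc3OCOC)oc2c1
A4 | alternative 2 | 5-methoxy-3-(methoxymethoxy)-2-[5-methyl-2-(triphenylphosphoranylidene)hex-4-enoyl]phenyl 4-methoxy-2,5-bis(methoxymethoxy)benzoate | COCOc1cc(OC)cc(OC(=O)c2cc(OCOC)c(OC)cc2OCOC)c1C(=O)C(CC=C(C)C)=P(c1ccccc1)(c1ccccc1)c1ccccc1
A5 | alternative 2 | 2-[2,5-bis(methoxymethoxy)-4-methoxyphenyl]-7-methoxy-5-(methoxymethoxy)-3-(3-methylbut-2-enyl)chromen-4-one | COCOc1cc(OC)cc2oc(-c3cc(OCOC)c(OC)cc3OCOC)c(CC=C(C)C)c(=O)c12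
A6 | alternative 3 | 1-(2-fluoro-4,6-dimethoxyphenyl)-2-(3-methylbut-2-enyl)-3-(2,4,5-trimethoxyphenyl)propane-1,3-dione (racemic) | COc1cc(F)c(C(=O)C(CC=C(C)C)C(=O)c2cc(OC)c(OC)cc2OC)c(OC)c1
A7 | alternative 3 | 5,7-dimethoxy-3-(3-methylbut-2-enyl)-2-(2,4,5-trimethoxyphenyl)chromen-4-one | COc1cc(OC)c2c(=O)c(CC=C(C)C)c(-c3cc(OC)c(OC)cc3OC)oc2c1
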